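If you take over this flask, here is what it holds and what it will do.

    spent carrier + salt in the second phase ⇌ fresh carrier + spent salt in the second phase (K1 = 1.0, k1 = 590 L mol⁻¹ s⁻¹)
    substrate + fresh carrier → product + spent carrier (k2 = 540 L mol⁻¹ s⁻¹)
    added ligand + fresh carrier ⇌ idle complex (K3 = 4000 L mol⁻¹, k3 = 12000 L mol⁻¹ s⁻¹)
    spent carrier → spent catalyst (k4 = 0.060 s⁻¹)

substrate 0.50 mM; salt in the second phase 1.50 mM; spent carrier 25 µM; added ligand 99 µM; volume of the second phase over the first 2.0

- the form that holds most of the catalyst when 5.0 % of the substrate are converted (spent catalyst / spent carrier / idle complex / fresh carrier)
- its share of the catalyst then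
- factor on the rate of making product when 5.0 % of the substrate are converted if spent carrier is charged twice over
- factor on the rate when 5.0 % of the substrate are converted if spent carrier is charged at 5.0 µM instead

**What stands.** Spent carrier either takes up salt and returns as fresh carrier, or dies to spent catalyst. The salt counts over its own phase, 0.750 mM, so the return runs at 0.44 s⁻¹ per spent carrier and the death at 0.060 s⁻¹.

**The count.** Keep one number, N = 7.38: the lifetime yield, the product one carrier makes before it dies, counting the forward step of the return with the salt as charged, which is that return rate over the death rate. I take the rate to follow live carrier, meaning every form but spent catalyst, reckoned as the charge less product over N. At 5.0 % conversion that count gives 21.6 µM in this flask.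

**When you come.** Expect more fresh carrier than spent carrier, making fresh carrier the resting state, since spent carrier leaves at 0.44 s⁻¹, faster than substrate takes fresh carrier at 0.27 s⁻¹. My reckoning gives no share.

**Don't touch.** Leave the charge of spent carrier alone. Doubled, it gives me a factor of 2.16 on the rate, more than the 2 of a first-order catalyst.

**The forecast.** It names fresh carrier at 41 %, a factor of 2.1 when doubled, lower than mine, and 0.07 at 5.0 µM, “far less than the proportional one-fifth”.

**What came.** In this flask at 10.2 s, fresh carrier holds 40.1 % of the catalyst, and doubling the charge gives a factor of 2.11. Spent catalyst stands at 21.8 % then, more than the 13.6 % that N gave me. In the flask charged at 5.0 µM, N allows 36.9 µM of product over the carrier's life, and 5.0 % conversion takes 25.0 µM, leaving 1.61 µM live by my count. Over the 21.6 µM of the first flask that is 0.0745, against the simulated 0.0710.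

(The constants used here belong to no real substance; the result is computed.)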